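Ring numbering used throughout (target numbering): O1, C2 (aryl), C3 (CH2O arm), C4 (OH), C5 (CH2).

## Analysis of the target

Target 21 is a monocyclic tetrahydrofuran. It carries a 3,4-dimethoxyphenyl group at C2, a CH2O arm at C3 acylated by 3,4-dimethoxybenzoic acid, and a free secondary hydroxyl at C4; C5 is an unsubstituted methylene. The three stereocentres are contiguous, (2S,3R,4S), and the aryl, acyloxymethyl and hydroxyl groups all lie on one face of the ring. This all-cis array is the most crowded diastereomer, so no centre may be left to equilibrate: C3 must not sit next to a carbonyl for long and C2 must not ionise. The sensitive points are the benzylic C2–O1 bond (the para-methoxy group favours acid ionisation and epimerisation), the two electron-rich arenes (which limit oxidants), and the primary ester, which sits cis to the C4 hydroxyl and can migrate under base. The difficulty is therefore stereochemical, not skeletal: three adjacent substituents must be placed cis under kinetic control. The strategy rests on the C3–C4 bond. C4–C5 is an oxygenated two-carbon unit at the aldehyde oxidation level, and C3, with its arm carried as a nitromethyl group next to the C2 carbinol, is the β-carbon of a nitroalkene. Joining the two forms C3–C4, after which the C2 hydroxyl closes O1–C5.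

## Retrosynthetic reasoning

**Ester and silyl ether.** 21 is cut at the acyl–oxygen bond of the ester to primary alcohol 18 and acid chloride 19, with the C4 hydroxyl kept as the silyl ether in 20. Making the ester last keeps it out of every basic or reducing step. The forward steps only have to acylate the one free hydroxyl and then remove silicon without acyl transfer to the cis C4 oxygen.

**The C3 arm.** The hydroxymethyl group of 18 is traced through aldehyde 17 and nitronate 16 to the nitromethyl group of 15. No skeletal bond is cut; a C–N bond is exchanged for C–O. Reading the arm as the α-carbon of a nitroalkane is what makes C3 an electrophilic carbon in the key step. The forward step must unmask the carbonyl and reduce it before C3, now α to an aldehyde, can epimerise.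

**C5.** The C5 methylene of 15 is taken back to the hemiacetal carbon of lactol 14. The forward step is an ionic reduction of the cyclic hemiacetal that must leave the benzylic C2–O1 bond alone.

**O1–C5 and C3–C4 (key disconnection).** 14 is opened at O1–C5 to hydroxy aldehyde 13, and 13 is cut at C3–C4 into nitroalkenol 11 and aldehyde 12. This is the only cut that divides the ring into a two-carbon and a three-carbon piece with matching natural polarity (enamine α-carbon against nitroalkene β-carbon). It creates C3 and C4 in one bond-forming event in an open transition state, not on a preformed ring where the all-cis isomer would be disfavoured. The forward reaction must give the syn relation between C3 and C4 and place the C3 arm cis to the C2 aryl.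

**Nitroalkene.** 11 comes from its silyl ether 10. The C=C bond of 10 is cut through mesylate 9 and nitro alcohol 8 to aldehyde 6 and nitromethane 7 (Henry disconnection). The forward steps must keep the benzylic stereocentre of 6, which is α to an aldehyde, intact.

**Carbinol.** 6 is the partially reduced form of ester 5, the silyl ether of mandelate 4. 4 comes from keto ester 3 by enantioselective reduction, which sets the future C2. 3 is cut at the aryl–carbonyl bond to veratrole 1 and acid chloride 2.

## Alternatives that were turned down

**Alternative 1: aldol-lactonisation to a fused β-lactone.**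
- Disconnection: C3–C4 and the C4–O bond of a β-lactone, back to (S)-3-(3,4-dimethoxyphenyl)-3-(2-oxoethoxy)propanoic acid A1.
- Forward key step: carboxyl activation (2-chloro-1-methylpyridinium iodide, i-Pr2NEt) and acyl transfer to a chiral isothiourea; the ammonium enolate adds to the tethered aldehyde, closing the tetrahydrofuran, and the aldolate lactonises to (1S,2S,5S)-2-(3,4-dimethoxyphenyl)-3,6-dioxabicyclo[3.2.0]heptan-7-one A2.
- For it: the four-membered ring can only be cis-fused, so the C3/C4 cis relation is guaranteed by geometry. That is a firmer guarantee than the syn preference of an open transition state. A2 also holds the C3 carbon and the C4 oxygen together, so one hydride reduction and one selective primary acylation would finish. The route would be several steps shorter and needs neither a Nef step nor a lactol reduction. On these points it is stronger than the chosen route.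
- Against: the C2 aryl must end on the concave face of the bicycle, cis to the lactone. C2 is directly next to the enolate carbon, so the aryl will prefer the convex side and the catalyst must overrule a close substrate bias in a compact bicyclic transition state. In addition, the enolate of A1 has the ether oxygen as a leaving group on a p-alkoxybenzylic β-carbon, which invites E1cB loss to a cinnamoyl species.
- Comparison: the chosen strategy is longer, but it sets C3 in an acyclic transition state with no concave-face penalty, and its carbanionic intermediates (nitronates) have no β-leaving group.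

**Alternative 2: vinyl oxirane to dihydrofuran ring expansion.**
- Disconnection: O1–C5, back to [(3R)-3-(3,4-dimethoxyphenyl)-2-vinyloxiran-2-yl]methanol A3.
- Forward key step: Cu(hfacac)2 opens the allylic C3–O bond and the oxygen closes on the vinyl terminus, giving [(2R)-2-(3,4-dimethoxyphenyl)-2,5-dihydrofuran-3-yl]methanol A4 with C2 untouched.
- For it: the C2 configuration can come from a Sharpless epoxidation, at least as dependable as the ketone reduction used here. The ring expansion is catalytic and atom-economical, and A4 already has the free hydroxymethyl group.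
- Against: A4 has one of the three stereocentres and no oxygen at C4. Hydroboration of C3=C4 adds H (to C3) and boron (to C4) to the same face, so the C3 arm and the C4 hydroxyl would end trans. Correction needs an oxidation–reduction or inversion at C4, through a C4 ketone whose β-carbon C2 carries the ring oxygen (ring opening by retro-oxa-Michael). The electron-rich aryl epoxide of A3 can also ionise at the benzylic carbon instead of the allylic one, and A4, being benzylic and allylic at C2, is prone to aromatise to a furan.
- Comparison: the chosen key step delivers C3, C4 and the C4 oxygen together, where this alternative needs three to four extra operations after its key step.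

**Alternative 3: enantioselective carbenoid C–H insertion.**
- Disconnection: C2–C3, back to methyl 2-diazo-4-[(3,4-dimethoxybenzyl)oxy]-3-oxobutanoate A5.
- Forward key step: Rh2(PTTL)4 (enantiomer chosen for the configuration of A6) forms the carbenoid at C3, which inserts into one benzylic C–H bond to give methyl (2R)-2-(3,4-dimethoxyphenyl)-4-hydroxy-2,5-dihydrofuran-3-carboxylate A6 (enol form of the 4-oxotetrahydrofuran-3-carboxylate).
- For it: the shortest assembly of the whole skeleton; the ester is the C3 arm and the C4 carbonyl is ready to become the hydroxyl. In step count it is stronger than the chosen route.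
- Against: an acceptor/acceptor carbenoid must choose one enantiotopic benzylic hydrogen while competing with attack on the very electron-rich arene (Buchner-type addition, aromatic substitution) and on the ether oxygen. The single stereocentre it sets, C2 of A6, is β to the ester of an enolised β-keto ester, so retro-oxa-Michael opening and re-closure can erase it. C3 and C4 would then both have to be set cis to the aryl by reduction, against the thermodynamic preference at the epimerisable C3.
- Comparison: the chosen strategy fixes C2 as a simple carbinol before ring formation and creates C3 and C4 under catalyst control in the ring-forming step.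

Key step: step 8

Assumption (chemistry): the enamine of 12 is taken to react through its E geometry from the face away from the diphenyl(silyloxy)methyl group, as enamines of simple aldehydes do; the choice of the R catalyst rests on this.

## Route

Step 1
Reactants: 1 veratrole (1,2-dimethoxybenzene); 2 methyl chlorooxoacetate
Product: 3 methyl 2-(3,4-dimethoxyphenyl)-2-oxoacetate
Conditions: AlCl3 (1.3 equiv), CH2Cl2, 0 °C to rt
Reagents that add atoms: none
Why: Friedel–Crafts acylation; the acid chloride carbon of 2 is the more electrophilic carbonyl and substitution occurs para to one methoxy group, the least hindered activated position. The keto ester deactivates the ring against a second acylation.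

Step 2
Reactants: 3 methyl 2-(3,4-dimethoxyphenyl)-2-oxoacetate
Product: 4 methyl (R)-2-(3,4-dimethoxyphenyl)-2-hydroxyacetate
Conditions: RuCl[(S,S)-TsDPEN](p-cymene) (1 mol%), HCO2H–Et3N (5:2), DMF, 25 °C
Reagents that add atoms: none
Why: Asymmetric transfer hydrogenation of an aryl ketone; hydride and proton pass from the Ru–H/N–H unit in a six-membered transition state with the aryl group held against the p-cymene ligand. With the (S,S) ligand this places the hydroxyl as in (S)-1-arylethanols, which is the R descriptor here because CO2Me outranks aryl; this sets the future C2.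

Step 3
Reactants: 4 methyl (R)-2-(3,4-dimethoxyphenyl)-2-hydroxyacetate
Product: 5 methyl (R)-2-[(tert-butyldimethylsilyl)oxy]-2-(3,4-dimethoxyphenyl)acetate
Conditions: TBSCl, imidazole, DMF, rt
Reagents that add atoms: tert-butyldimethylsilyl chloride, CC(C)(C)[Si](C)(C)Cl
Why: Silyl ether formation through the N-silylimidazolium ion; the stereocentre is not touched. The ether is needed because a free α-hydroxy aldehyde would dimerise in the next steps.

Step 4
Reactants: 5 methyl (R)-2-[(tert-butyldimethylsilyl)oxy]-2-(3,4-dimethoxyphenyl)acetate
Product: 6 (R)-2-[(tert-butyldimethylsilyl)oxy]-2-(3,4-dimethoxyphenyl)acetaldehyde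
Conditions: i-Bu2AlH (1.1 equiv), CH2Cl2, −78 °C; MeOH then aqueous Rochelle salt; used crude
Reagents that add atoms: none
Why: Partial reduction of an ester; at −78 °C the aluminium hemiacetal, stabilised by the α-silyloxy oxygen, persists and releases the aldehyde only on work-up. The crude aldehyde is used at once to protect the α-stereocentre.

Step 5
Reactants: 6 (R)-2-[(tert-butyldimethylsilyl)oxy]-2-(3,4-dimethoxyphenyl)acetaldehyde; 7 nitromethane
Product: 8 (1R)-1-[(tert-butyldimethylsilyl)oxy]-1-(3,4-dimethoxyphenyl)-3-nitropropan-2-ol (both C2 epimers)
Conditions: MeNO2 (solvent), Et3N (0.2 equiv), 0 °C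
Reagents that add atoms: none
Why: Henry (nitroaldol) reaction; with nitromethane in large excess the nitronate should add to the aldehyde faster than the weak amine enolises it. The new carbinol centre is formed as a mixture and is removed in step 6.

Step 6
Reactants: 8 (1R)-1-[(tert-butyldimethylsilyl)oxy]-1-(3,4-dimethoxyphenyl)-3-nitropropan-2-ol
Product: 10 tert-butyl{[(1S,2E)-1-(3,4-dimethoxyphenyl)-3-nitroprop-2-en-1-yl]oxy}dimethylsilane, via secondary mesylate 9 (not isolated)
Conditions: MsCl (1.5 equiv), Et3N (3 equiv), CH2Cl2, −20 °C
Reagents that add atoms: none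
Why: Mesylation followed by E1cB elimination through the nitronate; the conjugated E-nitroalkene is the thermodynamic product. The benzylic centre is not involved (its descriptor changes from R to S only because the priorities change).

Step 7
Reactants: 10 tert-butyl{[(1S,2E)-1-(3,4-dimethoxyphenyl)-3-nitroprop-2-en-1-yl]oxy}dimethylsilane
Product: 11 (1S,2E)-1-(3,4-dimethoxyphenyl)-3-nitroprop-2-en-1-ol
Conditions: 48% aq. HF, MeCN, 0 °C; used without storage
Reagents that add atoms: none
Why: Acidic fluoride desilylation; this avoids basic fluoride sources, which would add to the nitroalkene or remove its acidic γ-hydrogen. The nitrovinyl group disfavours benzylic ionisation under these weakly acidic conditions.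

Step 8
Reactants: 11 (1S,2E)-1-(3,4-dimethoxyphenyl)-3-nitroprop-2-en-1-ol; 12 (tert-butyldimethylsilyloxy)acetaldehyde
Product: 14 (3S,4S,5S)-3-[(tert-butyldimethylsilyl)oxy]-5-(3,4-dimethoxyphenyl)-4-(nitromethyl)tetrahydrofuran-2-ol (anomeric mixture), via open-chain hydroxy aldehyde 13 (not isolated)
Conditions: (R)-α,α-diphenylprolinol trimethylsilyl ether (15 mol%), 4-nitrophenol (15 mol%), 12 (2 equiv), toluene, 0 °C to rt
Reagents that add atoms: none
Why: Enamine-catalysed Michael addition followed by hemiacetalisation, the closest known type being the syn-selective addition of α-oxygenated aldehydes to nitroalkenes under diarylprolinol silyl ether catalysis and the Michael–hemiacetalisation cascades of hydroxyl-bearing nitroalkenes. Aldehyde 12 condenses with the amine to the E-enamine, whose face next to the diphenyl(trimethylsilyloxy)methyl group is blocked, so its α-carbon (future C4) bonds to the β-carbon of 11 (future C3) from the open face. The two π systems meet in an acyclic synclinal arrangement with the nitro group near the enamine nitrogen, which gives the syn adduct and hence the C3 and C4 substituents cis on the ring. C4 is fixed by the catalyst alone and C3 by the catalyst through this topology; with the R catalyst and the S carbinol both have the required configuration, the C3 arm cis to the aryl corresponding to attack anti to the carbinol oxygen in the conformer whose carbinol hydrogen eclipses the alkene. Hydrolysis of the iminium ion releases 13 and the catalyst, and the C2 hydroxyl adds to the aldehyde in a 5-exo-trig closure that forms O1–C5; the anomeric centre is uncontrolled and is removed in step 9. The step needs syn selectivity, secured by the E geometry of both partners, and the correct nitroalkene face, which relies on catalyst control outweighing the allylic stereocentre. Lactol formation takes the aldehyde out of the enamine equilibrium and so protects C4 against epimerisation. The weak acid co-catalyst speeds enamine turnover and keeps the medium from removing the γ-hydrogen of 11.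

Step 9
Reactants: 14 (3S,4S,5S)-3-[(tert-butyldimethylsilyl)oxy]-5-(3,4-dimethoxyphenyl)-4-(nitromethyl)tetrahydrofuran-2-ol
Product: 15 (2S,3S,4S)-4-[(tert-butyldimethylsilyl)oxy]-2-(3,4-dimethoxyphenyl)-3-(nitromethyl)tetrahydrofuran
Conditions: Et3SiH (3 equiv), BF3·OEt2 (2 equiv), CH2Cl2, −78 to −40 °C
Reagents that add atoms: none
Why: Ionic reduction of a lactol; the anomeric C–O bond ionises to the cyclic oxocarbenium ion much more readily than the benzylic ether at low temperature, and the silane delivers hydride to C5. C5 becomes a methylene, so no stereocentre is at stake, and C2, C3 and C4 are not touched.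

Step 10
Reactants: 15 (2S,3S,4S)-4-[(tert-butyldimethylsilyl)oxy]-2-(3,4-dimethoxyphenyl)-3-(nitromethyl)tetrahydrofuran
Product: 18 [(2S,3S,4S)-4-[(tert-butyldimethylsilyl)oxy]-2-(3,4-dimethoxyphenyl)tetrahydrofuran-3-yl]methanol, via sodium nitronate 16 (not isolated), via aldehyde 17 (not isolated)
Conditions: NaOMe (1.05 equiv), MeOH–CH2Cl2, 0 °C; O3, −78 °C, stopped when the nitronate is consumed; N2 purge; NaBH4 (3 equiv), −78 to 0 °C
Reagents that add atoms: ozone, [O-][O+]=O
Why: Nef-type oxidative cleavage of a nitronate by ozone followed by carbonyl reduction; the nitronate carbon is far more nucleophilic toward ozone than the dimethoxyarenes, one oxygen atom is transferred and nitrite leaves. Borohydride added at −78 °C should reduce aldehyde 17 before its α-centre C3 can epimerise or a β-oxygen can be eliminated.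

Step 11
Reactants: 18 [(2S,3S,4S)-4-[(tert-butyldimethylsilyl)oxy]-2-(3,4-dimethoxyphenyl)tetrahydrofuran-3-yl]methanol; 19 3,4-dimethoxybenzoyl chloride
Product: 20 [(2S,3S,4S)-4-[(tert-butyldimethylsilyl)oxy]-2-(3,4-dimethoxyphenyl)tetrahydrofuran-3-yl]methyl 3,4-dimethoxybenzoate
Conditions: 19 (1.2 equiv), Et3N, DMAP (cat.), CH2Cl2, 0 °C to rt
Reagents that add atoms: none
Why: Acylation of a primary alcohol through the acylpyridinium ion; the only other hydroxyl is silylated, so no selectivity is required.

Step 12
Reactants: 20 [(2S,3S,4S)-4-[(tert-butyldimethylsilyl)oxy]-2-(3,4-dimethoxyphenyl)tetrahydrofuran-3-yl]methyl 3,4-dimethoxybenzoate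
Product: 21 [(2S,3R,4S)-2-(3,4-dimethoxyphenyl)-4-hydroxytetrahydrofuran-3-yl]methyl 3,4-dimethoxybenzoate (target)
Conditions: HF·pyridine, pyridine–THF, 0 °C to rt
Reagents that add atoms: none
Why: Buffered acidic fluoride desilylation; it avoids basic fluoride, which could move the ester to the cis C4 hydroxyl, and is too weakly acidic to ionise the benzylic C2–O1 bond. The C3 descriptor changes from S to R only because the priorities change.

## Compound list

1 | veratrole (1,2-dimethoxybenzene) | COc1ccccc1OC | starting material
2 | methyl chlorooxoacetate | COC(=O)C(Cl)=O | starting material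
3 | methyl 2-(3,4-dimethoxyphenyl)-2-oxoacetate | COC(=O)C(=O)c1ccc(OC)c(OC)c1 | intermediate
4 | methyl (R)-2-(3,4-dimethoxyphenyl)-2-hydroxyacetate | O[C@@H](C(=O)OC)c1ccc(OC)c(OC)c1 | intermediate
5 | methyl (R)-2-[(tert-butyldimethylsilyl)oxy]-2-(3,4-dimethoxyphenyl)acetate | CC(C)(C)[Si](C)(C)O[C@@H](C(=O)OC)c1ccc(OC)c(OC)c1 | intermediate
6 | (R)-2-[(tert-butyldimethylsilyl)oxy]-2-(3,4-dimethoxyphenyl)acetaldehyde | CC(C)(C)[Si](C)(C)O[C@@H](C=O)c1ccc(OC)c(OC)c1 | intermediate
7 | nitromethane | C[N+](=O)[O-] | starting material
8 | (1R)-1-[(tert-butyldimethylsilyl)oxy]-1-(3,4-dimethoxyphenyl)-3-nitropropan-2-ol (both C2 epimers) | CC(C)(C)[Si](C)(C)O[C@@H](C(O)C[N+](=O)[O-])c1ccc(OC)c(OC)c1 | intermediate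
9 | (1R)-1-[(tert-butyldimethylsilyl)oxy]-1-(3,4-dimethoxyphenyl)-3-nitropropan-2-yl methanesulfonate (not isolated) | CC(C)(C)[Si](C)(C)O[C@@H](C(OS(C)(=O)=O)C[N+](=O)[O-])c1ccc(OC)c(OC)c1 | intermediate
10 | tert-butyl{[(1S,2E)-1-(3,4-dimethoxyphenyl)-3-nitroprop-2-en-1-yl]oxy}dimethylsilane | CC(C)(C)[Si](C)(C)O[C@@H](/C=C/[N+](=O)[O-])c1ccc(OC)c(OC)c1 | intermediate
11 | (1S,2E)-1-(3,4-dimethoxyphenyl)-3-nitroprop-2-en-1-ol | O[C@@H](/C=C/[N+](=O)[O-])c1ccc(OC)c(OC)c1 | intermediate
12 | (tert-butyldimethylsilyloxy)acetaldehyde | CC(C)(C)[Si](C)(C)OCC=O | starting material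
13 | (2S,3S,4S)-2-[(tert-butyldimethylsilyl)oxy]-4-(3,4-dimethoxyphenyl)-4-hydroxy-3-(nitromethyl)butanal (not isolated) | [O-][N+](=O)C[C@H]([C@H](O[Si](C)(C)C(C)(C)C)C=O)[C@H](O)c1ccc(OC)c(OC)c1 | intermediate
14 | (3S,4S,5S)-3-[(tert-butyldimethylsilyl)oxy]-5-(3,4-dimethoxyphenyl)-4-(nitromethyl)tetrahydrofuran-2-ol (anomeric mixture) | [O-][N+](=O)C[C@@H]1[C@H](O[Si](C)(C)C(C)(C)C)C(O)O[C@@H]1c1ccc(OC)c(OC)c1 | intermediate
15 | (2S,3S,4S)-4-[(tert-butyldimethylsilyl)oxy]-2-(3,4-dimethoxyphenyl)-3-(nitromethyl)tetrahydrofuran | [O-][N+](=O)C[C@@H]1[C@H](O[Si](C)(C)C(C)(C)C)CO[C@@H]1c1ccc(OC)c(OC)c1 | intermediate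
16 | sodium nitronate of 15 (not isolated) | [Na+].[O-][N+]([O-])=C[C@@H]1[C@H](O[Si](C)(C)C(C)(C)C)CO[C@@H]1c1ccc(OC)c(OC)c1 | intermediate
17 | (2S,3S,4S)-4-[(tert-butyldimethylsilyl)oxy]-2-(3,4-dimethoxyphenyl)tetrahydrofuran-3-carbaldehyde (not isolated) | O=C[C@@H]1[C@H](O[Si](C)(C)C(C)(C)C)CO[C@@H]1c1ccc(OC)c(OC)c1 | intermediate
18 | [(2S,3S,4S)-4-[(tert-butyldimethylsilyl)oxy]-2-(3,4-dimethoxyphenyl)tetrahydrofuran-3-yl]methanol | OC[C@@H]1[C@H](O[Si](C)(C)C(C)(C)C)CO[C@@H]1c1ccc(OC)c(OC)c1 | intermediate
19 | 3,4-dimethoxybenzoyl chloride | COc1ccc(C(Cl)=O)cc1OC | starting material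
20 | [(2S,3S,4S)-4-[(tert-butyldimethylsilyl)oxy]-2-(3,4-dimethoxyphenyl)tetrahydrofuran-3-yl]methyl 3,4-dimethoxybenzoate | COc1ccc(C(=O)OC[C@@H]2[C@H](O[Si](C)(C)C(C)(C)C)CO[C@@H]2c2ccc(OC)c(OC)c2)cc1OC | intermediate
21 | [(2S,3R,4S)-2-(3,4-dimethoxyphenyl)-4-hydroxytetrahydrofuran-3-yl]methyl 3,4-dimethoxybenzoate | COc1ccc(C(=O)OC[C@@H]2[C@H](O)CO[C@@H]2c2ccc(OC)c(OC)c2)cc1OC | target

## Step count and least certain steps

Total: 12 steps. Longest linear sequence: 12 steps (1 to 21); 7, 12 and 19 are purchased.

**Step 8 (key step).** Two processes are most likely to fail. First, the amine may remove the benzylic γ-hydrogen of 11, which is vinylogously acidic through the nitroalkene, leading to isomerisation or to oxa-Michael oligomerisation through the free hydroxyl. Second, facial selectivity at C3 may be poor if the intrinsic bias of the carbinol opposes the catalyst. That bias cannot be predicted securely: with the C–O bond anti to the incoming nucleophile, the hydrogen-inside and aryl-inside conformers lead to opposite C2/C3 relations.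

Fallback: set out from silyl ether 10 (step 7 is omitted) and 12. The same amine-catalysed Michael addition, now without a free hydroxyl, should give (2S,3S,4S)-2,4-bis[(tert-butyldimethylsilyl)oxy]-4-(3,4-dimethoxyphenyl)-3-(nitromethyl)butanal F1. Reductive etherification of F1 (BiBr3 cat., Et3SiH, MeCN, 0 °C) would then close O1–C5: only the benzylic silyl ether oxygen can reach the activated aldehyde in a five-membered closure, and the resulting oxocarbenium ion is reduced by the silane. This comes back to the route at 15.

**Step 10.** The likely failures are over-oxidation of the dimethoxyphenyl ring by ozone once the nitronate is consumed, and epimerisation at C3 (or β-elimination of a ring or silyl oxygen) while the all-cis aldehyde is present in a basic medium.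

Fallback: from 15, oxidation of the primary nitro group with NaNO2 and AcOH in DMSO at 35 °C (through the nitrolic acid) would give (2S,3S,4S)-4-[(tert-butyldimethylsilyl)oxy]-2-(3,4-dimethoxyphenyl)tetrahydrofuran-3-carboxylic acid F2 without ozone and without an aldehyde stage. Reduction of the acid with BH3·THF at 0 °C returns to the route at 18.

**Step 9.** The Lewis acid may ionise the benzylic C2–O1 bond, which the dimethoxyphenyl group stabilises as a cation. That would epimerise C2 toward the less crowded isomer or lead to reductive ring opening; partial loss of the silyl ether is a lesser concern.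

Fallback: from 14, NaBH4 in MeOH at 0 °C would reduce the open-chain tautomer to (1S,2S,3S)-3-[(tert-butyldimethylsilyl)oxy]-1-(3,4-dimethoxyphenyl)-2-(nitromethyl)butane-1,4-diol F3. TsCl in pyridine would sulfonylate the primary hydroxyl to (2S,3S,4S)-2-[(tert-butyldimethylsilyl)oxy]-4-(3,4-dimethoxyphenyl)-4-hydroxy-3-(nitromethyl)butyl 4-methylbenzenesulfonate F4. The benzylic hydroxyl then displaces the tosylate in a 5-exo-tet closure that breaks no bond at C2, returning to the route at 15.

**Step 5.** Enolisation of 6, whose α-hydrogen is benzylic and next to an aldehyde, would erode the enantiopurity of the future C2 during the base-mediated nitroaldol. Any minor enantiomer carried forward would give a diastereomeric lactol in step 8 and could be removed at 14, but material would be lost.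

Fallback: from 6, non-basic methylenation (Zn, CH2Br2, TiCl4, THF; Takai–Lombardo) would give (S)-tert-butyl{[1-(3,4-dimethoxyphenyl)prop-2-en-1-yl]oxy}dimethylsilane F5. Radical nitration–elimination of the terminal alkene (AgNO2, TEMPO, 4 Å molecular sieves, 1,2-dichloroethane, 70 °C) would give the E-nitroalkene and return to the route at 10.

## Further compounds

F1 | step 8 | (2S,3S,4S)-2,4-bis[(tert-butyldimethylsilyl)oxy]-4-(3,4-dimethoxyphenyl)-3-(nitromethyl)butanal | [O-][N+](=O)C[C@H]([C@H](O[Si](C)(C)C(C)(C)C)C=O)[C@H](O[Si](C)(C)C(C)(C)C)c1ccc(OC)c(OC)c1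
F2 | step 10 | (2S,3S,4S)-4-[(tert-butyldimethylsilyl)oxy]-2-(3,4-dimethoxyphenyl)tetrahydrofuran-3-carboxylic acid | OC(=O)[C@@H]1[C@H](O[Si](C)(C)C(C)(C)C)CO[C@@H]1c1ccc(OC)c(OC)c1
F3 | step 9 | (1S,2S,3S)-3-[(tert-butyldimethylsilyl)oxy]-1-(3,4-dimethoxyphenyl)-2-(nitromethyl)butane-1,4-diol | [O-][N+](=O)C[C@H]([C@H](O[Si](C)(C)C(C)(C)C)CO)[C@H](O)c1ccc(OC)c(OC)c1
F4 | step 9 | (2S,3S,4S)-2-[(tert-butyldimethylsilyl)oxy]-4-(3,4-dimethoxyphenyl)-4-hydroxy-3-(nitromethyl)butyl 4-methylbenzenesulfonate | [O-][N+](=O)C[C@H]([C@H](O[Si](C)(C)C(C)(C)C)COS(=O)(=O)c1ccc(C)cc1)[C@H](O)c1ccc(OC)c(OC)c1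
F5 | step 5 | (S)-tert-butyl{[1-(3,4-dimethoxyphenyl)prop-2-en-1-yl]oxy}dimethylsilane | CC(C)(C)[Si](C)(C)O[C@@H](C=C)c1ccc(OC)c(OC)c1
A1 | alternative 1 | (S)-3-(3,4-dimethoxyphenyl)-3-(2-oxoethoxy)propanoic acid | OC(=O)C[C@H](OCC=O)c1ccc(OC)c(OC)c1
A2 | alternative 1 | (1S,2S,5S)-2-(3,4-dimethoxyphenyl)-3,6-dioxabicyclo[3.2.0]heptan-7-one (all-cis) | O=C1[C@@H]2[C@H](O1)CO[C@@H]2c2ccc(OC)c(OC)c2
A3 | alternative 2 | [(3R)-3-(3,4-dimethoxyphenyl)-2-vinyloxiran-2-yl]methanol (either configuration at the quaternary carbon) | OCC1(C=C)O[C@@H]1c1ccc(OC)c(OC)c1
A4 | alternative 2 | [(2R)-2-(3,4-dimethoxyphenyl)-2,5-dihydrofuran-3-yl]methanol | OCC1=CCO[C@@H]1c1ccc(OC)c(OC)c1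
A5 | alternative 3 | methyl 2-diazo-4-[(3,4-dimethoxybenzyl)oxy]-3-oxobutanoate | COC(=O)C(=[N+]=[N-])C(=O)COCc1ccc(OC)c(OC)c1
A6 | alternative 3 | methyl (2R)-2-(3,4-dimethoxyphenyl)-4-hydroxy-2,5-dihydrofuran-3-carboxylate (enol form of the 4-oxotetrahydrofuran-3-carboxylate) | COC(=O)C1=C(O)CO[C@@H]1c1ccc(OC)c(OC)c1
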